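**Plan**
1. Retrosynthesis: first the primary acetate C–O bond is cut, then the side-chain C=C bond (cross-metathesis back to an 8-allyl group), then together the C4–C4a and O1–C8a bonds of the pyranone ring.
2. The double cut is possible because ring C is tied to ring A by an acyl carbon (C4 on C4a) and an ether oxygen (O1 on C8a) on neighbouring carbons, with the 5-oxygen next to C4a. O1–C2–C3–C4 is then a β-aryl-β-lactone, and C4a/C8a is an aryne whose flanking alkoxy group fixes the orientation.
3. Forward: ring A is built first as an allyl-bearing bis(MOM) o-silylaryl triflate, then the four-membered lactone is made, then the key step grows the lactone by the two aryne carbons into six-membered ring C. The chain is lengthened last.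
4. Stereochemistry: C2 is set as (S) by a BINOL–Ti Mukaiyama aldol and carried through lactonisation and ring expansion with its C–O bond never broken. The E alkene comes from cross-metathesis with methacrolein.
5. Helpers: the catechol is carried as its diacetate (keeps the benzylic C–O bond of the lactone from ionising) and the ring-A phenols as MOM ethers. All four are removed in one acid step before a lipase places the single acetate.

Key step: step 9

Remark: (S)-BINOL is assumed to give the (S)-aldol 16, as expected by analogy with benzaldehyde; should the sense prove opposite, (R)-BINOL is used and nothing else changes.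

**Step 1**
Reactants: 1 phloroglucinol
Product: 2 3,5-bis(methoxymethoxy)phenol
Conditions: NaH (2 equiv), MOMCl (2 equiv), DMF, 0 °C to 23 °C
Reagents that add atoms: chloromethyl methyl ether, COCCl
Why: Williamson-type O-alkylation of the phenoxide by the hard electrophile MOMCl; with two equivalents the bis-ether should be the main component of a statistical mixture from which the mono- and tris-ethers are separated and recycled.

**Step 2**
Reactants: 2 3,5-bis(methoxymethoxy)phenol
Product: 3 2-bromo-3,5-bis(methoxymethoxy)phenol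
Conditions: NBS (1.0 equiv), CH2Cl2, −78 °C
Reagents that add atoms: N-bromosuccinimide, O=C1CCC(=O)N1Br
Why: Electrophilic aromatic bromination, expected at one of the two equivalent positions ortho to the free hydroxyl group, which are less hindered than the position between the two OMOM groups.

**Step 3**
Reactants: 3 2-bromo-3,5-bis(methoxymethoxy)phenol
Product: 4 1-(allyloxy)-2-bromo-3,5-bis(methoxymethoxy)benzene
Conditions: allyl bromide, K2CO3, acetone, 56 °C
Reagents that add atoms: allyl bromide, C=CCBr
Why: Williamson ether synthesis on the phenoxide, the only acidic site.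

**Step 4**
Reactants: 4 1-(allyloxy)-2-bromo-3,5-bis(methoxymethoxy)benzene
Product: 6 2-allyl-6-bromo-3,5-bis(methoxymethoxy)phenol, via Claisen dienone 5 (not isolated)
Conditions: PhNEt2, 190 °C
Reagents that add atoms: none
Why: Aromatic Claisen rearrangement ([3,3]-sigmatropic shift) to the only free ortho position followed by tautomerisation of dienone 5, which places the allyl group on the carbon that becomes C8.

**Step 5**
Reactants: 6 2-allyl-6-bromo-3,5-bis(methoxymethoxy)phenol
Product: 10 2-allyl-3,5-bis(methoxymethoxy)-6-(trimethylsilyl)phenyl trifluoromethanesulfonate, via O-trimethylsilyl ether 7 (not isolated), via aryllithium 8 (not isolated), via lithium silylphenoxide 9 (not isolated)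
Conditions: (Me3Si)2NH, THF, 65 °C, evaporate; n-BuLi, THF, −100 °C to −78 °C; Tf2O, −100 °C to 23 °C
Reagents that add atoms: hexamethyldisilazane, C[Si](C)(C)N[Si](C)(C)C; triflic anhydride, O=S(=O)(OS(=O)(=O)C(F)(F)F)C(F)(F)F
Why: Standard route to o-silylaryl triflates by O-silylation, bromine–lithium exchange, 1,3 O-to-C silyl shift (retro-Brook rearrangement) and triflation of the phenoxide, all faster at low temperature than attack on the MOM or allyl groups.

**Step 6**
Reactants: 11 S-tert-butyl thioacetate
Product: 13 1-(tert-butylthio)-1-(trimethylsilyloxy)ethene, via lithium thioester enolate 12 (not isolated)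
Conditions: LiN(i-Pr)2, THF, −78 °C; Me3SiCl
Reagents that add atoms: chlorotrimethylsilane, C[Si](C)(C)Cl
Why: Kinetic enolisation of the thioester and O-silylation of the lithium enolate give the silyl ketene thioacetal needed for the Mukaiyama aldol reaction.

**Step 7**
Reactants: 13 1-(tert-butylthio)-1-(trimethylsilyloxy)ethene; 14 3,4-diacetoxybenzaldehyde
Product: 16 S-tert-butyl (S)-3-(3,4-diacetoxyphenyl)-3-hydroxypropanethioate, via aldol trimethylsilyl ether 15 (not isolated)
Conditions: Ti(O-i-Pr)4 (10 mol%), (S)-BINOL (20 mol%), 4 Å molecular sieves, Et2O, −20 °C; then 1 M HCl, THF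
Reagents that add atoms: none
Why: Catalytic asymmetric Mukaiyama aldol addition (Keck conditions) in which the BINOL–Ti Lewis acid binds the aldehyde and blocks one face, so that the new carbinol centre should be (S); the silyl ether is cleaved on acidic work-up.

**Step 8**
Reactants: 16 S-tert-butyl (S)-3-(3,4-diacetoxyphenyl)-3-hydroxypropanethioate
Product: 17 (S)-4-(3,4-diacetoxyphenyl)oxetan-2-one
Conditions: Hg(OCOCF3)2, Na2HPO4, MeCN, 23 °C
Reagents that add atoms: none
Why: Thiophilic activation of the S-tert-butyl thioester by divalent mercury (Masamune lactonisation) lets the β-hydroxyl group attack the acyl carbon in a 4-exo-trig closure, so the carbinol C–O bond is untouched and the (S) centre is retained, while the electron-poor diacetoxyphenyl group disfavours benzylic ionisation and decarboxylation.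

**Step 9**
Reactants: 10 2-allyl-3,5-bis(methoxymethoxy)-6-(trimethylsilyl)phenyl trifluoromethanesulfonate; 17 (S)-4-(3,4-diacetoxyphenyl)oxetan-2-one
Product: 19 (S)-8-allyl-2-(3,4-diacetoxyphenyl)-5,7-bis(methoxymethoxy)chroman-4-one, via aryne 18 (not isolated)
Conditions: CsF (3 equiv), MeCN/toluene, 23 °C, slow addition of 10
Reagents that add atoms: none
Why: Proposed new method: fluoride converts 10 into aryne 18; the ring oxygen of 17, more ether-like than an ordinary ester oxygen because the strained ring weakens ester resonance (or, equivalently, the benzylic alkoxide released by reversible fluoride attack at the acyl carbon), adds to the aryne carbon remote from the flanking OMOM group, and the aryl anion formed beside that OMOM group attacks the acyl carbon and expels the oxygen, so that the two aryne carbons are inserted into the C(acyl)–O bond. The closest known reaction types are aryne σ-insertion into the N–C(O) bond of amides and azetidin-2-ones (giving 2,3-dihydroquinolin-4-ones), the acyl-alkylation of arynes by cyclic β-ketoesters with two-atom ring expansion, and the formal O–C(O) insertion of carboxylic acids that gives o-hydroxyaryl ketones. Ring C is not closed from a chain but grows from the four-membered lactone by two atoms; its C4–C4a bond forms by 4-exo-trig attack of the aryl anion on the acyloxonium carbonyl (6-exo-trig on the acyl fluoride in the fluoride-relay variant), driven by loss of β-lactone strain and of the aryne triple bond. No new stereocentre is made: C2 is C4 of the lactone and its four bonds stay intact in both variants, so the (S) configuration is carried over. The step needs regioselective addition to the unsymmetrical aryne, secured by the inductive pull of the OMOM group next to one aryne carbon (aryne distortion, as in 3-alkoxybenzynes), and it needs the benzylic C–O bond not to ionise, secured by the two acetates, which make the aryl group a poor cation stabiliser.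

**Step 10**
Reactants: 19 (S)-8-allyl-2-(3,4-diacetoxyphenyl)-5,7-bis(methoxymethoxy)chroman-4-one
Product: 20 (S,E)-4-[2-(3,4-diacetoxyphenyl)-5,7-bis(methoxymethoxy)-4-oxochroman-8-yl]-2-methylbut-2-enal
Conditions: second-generation Hoveyda–Grubbs catalyst RuCl2(H2IMes)(=CH-C6H4-2-O-i-Pr) (5 mol%), methacrolein (10 equiv), 1,4-benzoquinone (10 mol%), CH2Cl2, 40 °C
Reagents that add atoms: methacrolein, CC(=C)C=O
Why: Olefin cross-metathesis of a terminal alkene with methacrolein, which should give the thermodynamically favoured (E)-trisubstituted enal, while benzoquinone suppresses ruthenium hydride isomerisation of the allyl group.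

**Step 11**
Reactants: 20 (S,E)-4-[2-(3,4-diacetoxyphenyl)-5,7-bis(methoxymethoxy)-4-oxochroman-8-yl]-2-methylbut-2-enal
Product: 21 (S)-2-(3,4-diacetoxyphenyl)-8-[(E)-4-hydroxy-3-methylbut-2-en-1-yl]-5,7-bis(methoxymethoxy)chroman-4-one
Conditions: NaBH4, EtOH/CH2Cl2, −78 °C
Reagents that add atoms: none
Why: Chemoselective 1,2-reduction of the aldehyde at low temperature, since the doubly ortho-substituted, electron-rich aryl ketone at C4 and the aryl acetates react much more slowly.

**Step 12**
Reactants: 21 (S)-2-(3,4-diacetoxyphenyl)-8-[(E)-4-hydroxy-3-methylbut-2-en-1-yl]-5,7-bis(methoxymethoxy)chroman-4-one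
Product: 22 (S)-2-(3,4-dihydroxyphenyl)-5,7-dihydroxy-8-[(E)-4-hydroxy-3-methylbut-2-en-1-yl]chroman-4-one
Conditions: HCl (1 M), MeOH, 40 °C
Reagents that add atoms: none
Why: Acid-catalysed acetal exchange removes both MOM ethers and acid-catalysed methanolysis removes both aryl acetates, under conditions in which a flavanone does not open to the chalcone, so C2 is not epimerised.

**Step 13**
Reactants: 22 (S)-2-(3,4-dihydroxyphenyl)-5,7-dihydroxy-8-[(E)-4-hydroxy-3-methylbut-2-en-1-yl]chroman-4-one
Product: 23 Kanzonol S
Conditions: Candida antarctica lipase B (immobilised), vinyl acetate, THF/t-BuOMe, 40 °C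
Reagents that add atoms: vinyl acetate, CC(=O)OC=C
Why: Lipase-catalysed transesterification with an enol ester acylates primary aliphatic alcohols but not phenols, and tautomerisation of the released vinyl alcohol to acetaldehyde makes the step irreversible.

**Compound list**
1 | phloroglucinol | Oc1cc(O)cc(O)c1 | starting material
2 | 3,5-bis(methoxymethoxy)phenol | COCOc1cc(O)cc(OCOC)c1 | intermediate
3 | 2-bromo-3,5-bis(methoxymethoxy)phenol | COCOc1cc(O)c(Br)c(OCOC)c1 | intermediate
4 | 1-(allyloxy)-2-bromo-3,5-bis(methoxymethoxy)benzene | C=CCOc1cc(OCOC)cc(OCOC)c1Br | intermediate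
5 | 6-allyl-2-bromo-3,5-bis(methoxymethoxy)cyclohexa-2,4-dien-1-one (Claisen dienone) | C=CCC1C(=O)C(Br)=C(OCOC)C=C1OCOC | intermediate
6 | 2-allyl-6-bromo-3,5-bis(methoxymethoxy)phenol | C=CCc1c(O)c(Br)c(OCOC)cc1OCOC | intermediate
7 | [2-allyl-6-bromo-3,5-bis(methoxymethoxy)phenoxy]trimethylsilane | C=CCc1c(O[Si](C)(C)C)c(Br)c(OCOC)cc1OCOC | intermediate
8 | [3-allyl-4,6-bis(methoxymethoxy)-2-(trimethylsilyloxy)phenyl]lithium | C=CCc1c(O[Si](C)(C)C)c([Li])c(OCOC)cc1OCOC | intermediate
9 | lithium 2-allyl-3,5-bis(methoxymethoxy)-6-(trimethylsilyl)phenoxide | C=CCc1c(O[Li])c([Si](C)(C)C)c(OCOC)cc1OCOC | intermediate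
10 | 2-allyl-3,5-bis(methoxymethoxy)-6-(trimethylsilyl)phenyl trifluoromethanesulfonate | C=CCc1c(OS(=O)(=O)C(F)(F)F)c([Si](C)(C)C)c(OCOC)cc1OCOC | intermediate
11 | S-tert-butyl thioacetate | CC(=O)SC(C)(C)C | starting material
12 | lithium 1-(tert-butylthio)ethen-1-olate | C=C(O[Li])SC(C)(C)C | intermediate
13 | 1-(tert-butylthio)-1-(trimethylsilyloxy)ethene | C=C(O[Si](C)(C)C)SC(C)(C)C | intermediate
14 | 3,4-diacetoxybenzaldehyde | CC(=O)Oc1ccc(C=O)cc1OC(C)=O | starting material
15 | S-tert-butyl (S)-3-(3,4-diacetoxyphenyl)-3-(trimethylsilyloxy)propanethioate | CC(C)(C)SC(=O)C[C@H](O[Si](C)(C)C)c1ccc(OC(C)=O)c(OC(C)=O)c1 | intermediate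
16 | S-tert-butyl (S)-3-(3,4-diacetoxyphenyl)-3-hydroxypropanethioate | CC(C)(C)SC(=O)C[C@H](O)c1ccc(OC(C)=O)c(OC(C)=O)c1 | intermediate
17 | (S)-4-(3,4-diacetoxyphenyl)oxetan-2-one | O=C1C[C@@H](c2ccc(OC(C)=O)c(OC(C)=O)c2)O1 | intermediate
18 | 3-allyl-4,6-bis(methoxymethoxy)benzyne | C=CCC1=C(OCOC)C=C(OCOC)C#C1 | intermediate
19 | (S)-8-allyl-2-(3,4-diacetoxyphenyl)-5,7-bis(methoxymethoxy)chroman-4-one | C=CCc1c(OCOC)cc(OCOC)c2c1O[C@H](c1ccc(OC(C)=O)c(OC(C)=O)c1)CC2=O | intermediate
20 | (S,E)-4-[2-(3,4-diacetoxyphenyl)-5,7-bis(methoxymethoxy)-4-oxochroman-8-yl]-2-methylbut-2-enal | O=C/C(C)=C/Cc1c(OCOC)cc(OCOC)c2c1O[C@H](c1ccc(OC(C)=O)c(OC(C)=O)c1)CC2=O | intermediate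
21 | (S)-2-(3,4-diacetoxyphenyl)-8-[(E)-4-hydroxy-3-methylbut-2-en-1-yl]-5,7-bis(methoxymethoxy)chroman-4-one | OC/C(C)=C/Cc1c(OCOC)cc(OCOC)c2c1O[C@H](c1ccc(OC(C)=O)c(OC(C)=O)c1)CC2=O | intermediate
22 | (S)-2-(3,4-dihydroxyphenyl)-5,7-dihydroxy-8-[(E)-4-hydroxy-3-methylbut-2-en-1-yl]chroman-4-one | OC/C(C)=C/Cc1c(O)cc(O)c2c1O[C@H](c1ccc(O)c(O)c1)CC2=O | intermediate
23 | Kanzonol S, (S)-8-[(E)-4-acetoxy-3-methylbut-2-en-1-yl]-2-(3,4-dihydroxyphenyl)-5,7-dihydroxychroman-4-one | CC(=O)OC/C(C)=C/Cc1c(O)cc(O)c2c1O[C@H](c1ccc(O)c(O)c1)CC2=O | target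

**Step count and risks**
Total steps: 13. Longest linear sequence: 10 steps (steps 1–5 and 9–13, from phloroglucinol).

Steps most likely to fail:

Step 9 (Proposed new method). The lactone oxygen may prove too weak a nucleophile, so that the aryne is consumed by fluoride or by itself. Addition through the carbonyl oxygen followed by ionisation at the benzylic carbon would erode the configuration, and fluoride may slowly cleave the aryl acetates. Fallback from 10: the known addition of a carboxylic acid to an aryne with O-to-C acyl shift is run with commercial (E)-3,4-diacetoxycinnamic acid (CsF, THF, heat) through the same aryne 18. It should give (E)-1-[3-allyl-2-hydroxy-4,6-bis(methoxymethoxy)phenyl]-3-(3,4-diacetoxyphenyl)prop-2-en-1-one F1, which closes by oxa-Michael addition in the same flask (or with catalytic Et3N) to racemic 8-allyl-2-(3,4-diacetoxyphenyl)-5,7-bis(methoxymethoxy)chroman-4-one F2. Kinetic resolution by asymmetric transfer hydrogenation (RuCl(p-cymene)[(R,R)-TsDPEN], HCO2H/Et3N) should reduce the (R)-ketone to (2R,4R)-8-allyl-2-(3,4-diacetoxyphenyl)-5,7-bis(methoxymethoxy)chroman-4-ol F3 and leave the (S)-ketone, which is 19, where the route is rejoined. Ring C is then closed by C–O bond formation and the stereocentre comes from a resolution, not from the lactone.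

Step 2. Bromination may go para to the hydroxyl group (between the two OMOM groups) or twice. Fallback from 2: the phenol is converted into 3,5-bis(methoxymethoxy)phenyl N,N-diethylcarbamate F4 (Et2NCOCl, NaH, THF). Directed ortho-metalation (s-BuLi, TMEDA, THF, −78 °C) should give [2-(diethylcarbamoyloxy)-4,6-bis(methoxymethoxy)phenyl]lithium F5, which is quenched with BrCCl2CCl2Br to 2-bromo-3,5-bis(methoxymethoxy)phenyl N,N-diethylcarbamate F6. Hydrolysis (NaOH, EtOH, 80 °C) rejoins the route at 3. The position of the bromine is then fixed by the carbamate and not by the electronic bias of the ring.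

Step 12. Under protic acid the primary allylic alcohol may ionise, or the neighbouring 7-hydroxyl group may attack the chain (ring closure onto the side chain). Fallback from 19: the acid step is moved forward to where the chain is still a plain allyl group. HCl/MeOH should give (S)-8-allyl-2-(3,4-dihydroxyphenyl)-5,7-dihydroxychroman-4-one F7. Cross-metathesis with methacrolein (same ruthenium catalyst, which tolerates free phenols) should give (S,E)-4-[2-(3,4-dihydroxyphenyl)-5,7-dihydroxy-4-oxochroman-8-yl]-2-methylbut-2-enal F8. Reduction with NaBH(OAc)3 in THF/AcOH, acidic so that the free flavanone does not open to the chalcone, rejoins the route at 22.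

**Further compounds**
F1 | step 9 | (E)-1-[3-allyl-2-hydroxy-4,6-bis(methoxymethoxy)phenyl]-3-(3,4-diacetoxyphenyl)prop-2-en-1-one | C=CCc1c(O)c(C(=O)/C=C/c2ccc(OC(C)=O)c(OC(C)=O)c2)c(OCOC)cc1OCOC
F2 | step 9 | racemic 8-allyl-2-(3,4-diacetoxyphenyl)-5,7-bis(methoxymethoxy)chroman-4-one | C=CCc1c(OCOC)cc(OCOC)c2c1OC(c1ccc(OC(C)=O)c(OC(C)=O)c1)CC2=O
F3 | step 9 | (2R,4R)-8-allyl-2-(3,4-diacetoxyphenyl)-5,7-bis(methoxymethoxy)chroman-4-ol | C=CCc1c(OCOC)cc(OCOC)c2c1O[C@@H](c1ccc(OC(C)=O)c(OC(C)=O)c1)C[C@H]2O
F4 | step 2 | 3,5-bis(methoxymethoxy)phenyl N,N-diethylcarbamate | CCN(CC)C(=O)Oc1cc(OCOC)cc(OCOC)c1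
F5 | step 2 | [2-(diethylcarbamoyloxy)-4,6-bis(methoxymethoxy)phenyl]lithium | CCN(CC)C(=O)Oc1cc(OCOC)cc(OCOC)c1[Li]
F6 | step 2 | 2-bromo-3,5-bis(methoxymethoxy)phenyl N,N-diethylcarbamate | CCN(CC)C(=O)Oc1cc(OCOC)cc(OCOC)c1Br
F7 | step 12 | (S)-8-allyl-2-(3,4-dihydroxyphenyl)-5,7-dihydroxychroman-4-one | C=CCc1c(O)cc(O)c2c1O[C@H](c1ccc(O)c(O)c1)CC2=O
F8 | step 12 | (S,E)-4-[2-(3,4-dihydroxyphenyl)-5,7-dihydroxy-4-oxochroman-8-yl]-2-methylbut-2-enal | O=C/C(C)=C/Cc1c(O)cc(O)c2c1O[C@H](c1ccc(O)c(O)c1)CC2=O
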